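## Structural features

The target is a C30 bis(perhydrobenzoxepine): two trans-fused oxepane–cyclohexane bicycles, rings A/B and rings D/C, joined by the two-carbon tether C12–C13 that runs from C11 of ring B to C14 of ring C. The numbering used throughout is ring A = O, C2(Me2), C3, C4, C5, C6(Me), C7; ring B = C6–C11; ring C = C14–C19; ring D = C19–C23 plus the ether oxygen on C18. Each half carries a contiguous run of stereocentres, C3/C6/C7/C11 on one side and C22/C19/C18/C14/C15 on the other; reading the SMILES gives 3R,6R,7R,11S,14R,15S,18R,19R,22R. The halves have the same constitution and configuration from C2 to C9 and from C23 to C16, but differ at the centre: C10 is an exocyclic methylene carbon, whereas C15 keeps its methyl group and bears an axial tertiary acetate syn-diaxial to the C19 methyl group. Fragile points are that tertiary acetate (ionisation, elimination), the 1,1-disubstituted alkene (acid-induced migration), C11 once C10 is a carbonyl group, and the pair C3–OH/C22–OAc, which can only be told apart by the order of events. The real difficulty is the triad C14–C15–C19: a tertiary carbon between a quaternary carbon and a fully substituted oxygenated carbon, on a ring trans-fused to a seven-membered ether. The key step exploits the fact that C15 with its methyl group and oxygen, C14 and the chain C16–C23 map onto (3S,6E)-nerolidol, so C15 is bought and C14, C18, C19 and C22 are derived from it and from two epoxides.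

## Logic of the disconnections

27 to 26: the O–Si bond at C3 is cut last. A silyl ether is what keeps the C3 hydroxyl distinct from its chemical twin at C22, so 26 carries acetates at C15 and C22 and silicon at C3. The forward step must remove silicon without touching two esters or the exocyclic alkene.

26 to 25: C10=CH2 is cut back to a C10 carbonyl group. This postpones the isomerisable alkene to the end and makes C11 correctable, since its substituent is equatorial in the target. The forward step must be a methylenation that is not basic (acetates, C11) and still reaches a ketone next to a branched carbon.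

25 to 24 to 22: the C10–O bond and the C11–H bond are removed together, which leads back to the C10=C11 alkene. The gain is that C11 stops being a stereocentre of the coupling partner. The forward step must place boron on C10 and hydrogen on C11 from the face opposite the axial C6 methyl group, without reducing the acetates.

22 to 8 and 20: the C11–C12 bond is cut. It is an sp2–sp3 bond between two bicycles of similar size (C16 and C13), and both tether carbons stay with the ring C/D half as a vinyl group. The forward step (through 21) is a cross-coupling at an alkenyl carbon next to a quaternary centre, under base mild enough for two acetates.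

8 to 7: the two acyl C–O bonds are cut. Installing both acetates before the coupling means the ring C/D half never needs a protecting group. The demand is acylation of a hindered axial tertiary alcohol.

7 to 5 (key disconnection): the C14–C19 and O–C23 bonds are cut, the two epoxides are restored and C12 is tied back to silicon. Two rings, the quaternary C19 and the tertiary C14 disappear, leaving a chain whose only stereocentres are one carbinol carbon and two epoxides. The forward step needs regioselective epoxonium formation at C23, anti opening at C19 by carbon and not by the siloxane oxygen, and survival of the tertiary allylic C15–O bond.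

5 to 4 to 2 and 3: the ring C13=C14 double bond is cut (metathesis), then the Si–O bond. Carbon bookkeeping: of the fifteen carbons of 1, fourteen reach the target (C14–C23 and four methyl groups). The terminal vinyl carbon of 1 is excised in the ring closure, and C13 and C12 are the two inner carbons of the allyl group of 3. The dimethylsilylene unit is kept because 3 silylates a tertiary alcohol without a silyl triflate (which the epoxides would not survive) and leaves the allylsilane as electron-rich as a siloxane allows.

2 to 1: the four epoxide C–O bonds are cut. One reagent-controlled epoxidation sets C18, C19 and C22; the monosubstituted alkene must stay.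

20 to 18 to 17 to 16: the triflate O–S bond, then the C11=O bond (traced to the exocyclic allene), then the O–Si bond at C3 are cut. The ketone has hydrogens on one side only, so enol triflate formation needs no regiocontrol.

16 to 15: the C6–C11 and O–C2 bonds are cut, the same two-ring simplification as in the other half, here with a terminator of established type. The forward step needs anti opening at C6 by the alkyne carbon C11.

15 to 14 to 11 and 12, and 11 to 9: the epoxide C–O bonds, the C8–C9 bond (allylic sp3–sp3 coupling that must occur at the primary carbon with retention of the E alkene) and the bond between the alkyne and the silylmethyl carbon are cut, ending at three commercial building blocks.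

## Other disconnections considered

Alternative 1: Both cyclohexane rings are read as reduced anisoles and the C12–C13 tether as the bridge of a bibenzyl; the cut is at the two C–CH3 bonds on C6 and C19. Forward, potassium in ammonia reduces both rings of the bibenzyl bis-amide A1 and the two amide enolates are methylated to the bis-diene A2.
- In its favour: both quaternary centres are set in one flask under auxiliary control, the tether is present from the first step so no fragment coupling is needed, and the hidden twofold symmetry is used. On these three points it is better than the chosen plan. Its key step is also a well-understood enolate alkylation, whereas step 4 is untested, so it is better on certainty too.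
- Against it here: A2 contains neither oxepane and only two of the nine stereocentres. The hindered amide carbons (C5, C20) must be extended to C2 and C23, and the enol ether carbons (C7, C18) turned into trans-fused ether carbons without a cascade. The symmetric intermediate must also be differentiated late (C10 methylene against C15 acetoxy-methyl, C3–OH against C22–OAc).
- Step economy: clearly worse than the chosen plan, which makes a ring pair and three or four stereocentres per cascade.

Alternative 2: The cut is at O–C2 and C6–C11. Forward, Et2AlCl triggers the cascade of the diepoxy 2-(silylmethyl)alkene A3 to the ring A/B bicycle A4, which already has the C10 methylene group, the C11 stereocentre and C12 as a silyloxymethyl group.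
- In its favour: the mechanism is the same epoxonium cascade as in step 4 (equal), and its open-chain terminator is of proven type (better). For rings A/B it is shorter than my steps 9–12 and 14–16, because no ketone, hydroboration or methylenation is needed (better).
- Against it here: it solves the easier half and leaves C14/C15 to another method. A4 carries C12, so the union would be an sp3–sp3 bond at C12–C13, or a carbon of the other half would have to be discarded. The trisubstituted allylsilane must be made with defined geometry.
- Overall: a strong tactic for one half, but a weaker strategic centre than step 4 for this target.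

Alternative 3: The cut is at C14–C15. Forward, pyrrolidine and acetic acid convert the C13 aldehyde of keto aldehyde A5 into its enamine, which adds to the C15 methyl ketone to give the β-hydroxy aldehyde A6.
- In its favour: no Lewis acid comes near the tertiary oxygen (better on mildness). C13 arrives as a one-carbon aldehyde at the right oxidation level for a polar union (equal to or better than the vinyl group of 7). C14 can be equilibrated to the equatorial epimer (equal).
- Against it here: the oxepane with its quaternary C19 must already exist in A5, so the step builds one ring where step 4 builds two. C15 is set by the facial selectivity of addition to a methyl ketone instead of being bought. A6 is prone to retro-aldol cleavage and dehydration.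
- Step economy: worse, because A5 itself needs an oxepane synthesis of roughly the length of steps 1–4.

Key step: step 4

Assumption: (3S,6E)-nerolidol of high enantiomeric purity (the dextrorotatory natural trans isomer) is taken as purchasable.

Remark: the matched combination is (3S)-1 with the D-fructose-derived ketone, which gives 6R,7R,10R in 2 (C18, C19, C22 of the target).

Step 1
Reactants: 1 (3S,6E)-nerolidol
Product: 2 (3S,6R,7R,10R)-6,7:10,11-diepoxy-3,7,11-trimethyldodec-1-en-3-ol
Conditions: D-fructose-derived Shi ketone (0.6 equiv), Oxone (2KHSO5·KHSO4·K2SO4), K2CO3, Bu4NHSO4, Na2B4O7/Na2EDTA buffer, MeCN/CH2(OMe)2/H2O, 0 °C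
Reagents that add atoms: potassium peroxymonosulfate, [K+].[O-]S(=O)(=O)OO
Why: Shi epoxidation; the chiral dioxirane attacks both trisubstituted alkenes through the spiro transition state on the face that gives R at each CH carbon (6R,7R,10R), under reagent control and independent of C3. The monosubstituted vinyl group is too electron-poor to react.

Step 2
Reactants: 2 (3S,6R,7R,10R)-6,7:10,11-diepoxy-3,7,11-trimethyldodec-1-en-3-ol; 3 allylchlorodimethylsilane
Product: 4 allyl{[(3S,6R,7R,10R)-6,7:10,11-diepoxy-3,7,11-trimethyldodec-1-en-3-yl]oxy}dimethylsilane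
Conditions: Et3N, DMAP (cat.), CH2Cl2, 0 °C → rt
Reagents that add atoms: none
Why: O-silylation of the tertiary alcohol by a small, reactive chlorosilane under nucleophilic catalysis. The medium stays basic, so both epoxides survive and no stereocentre is touched.

Step 3
Reactants: 4 allyl{[(3S,6R,7R,10R)-6,7:10,11-diepoxy-3,7,11-trimethyldodec-1-en-3-yl]oxy}dimethylsilane
Product: 5 (6S)-2,2,6-trimethyl-6-{2-[(2R,3R)-3-{2-[(2R)-3,3-dimethyloxiran-2-yl]ethyl}-3-methyloxiran-2-yl]ethyl}-3,6-dihydro-2H-1,2-oxasiline
Conditions: second-generation Grubbs catalyst RuCl2(=CHPh)(PCy3)(H2IMes) (5 mol %), CH2Cl2 (0.01 M), 40 °C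
Reagents that add atoms: none
Why: Silicon-tethered ring-closing metathesis of two monosubstituted alkenes closes the six-membered oxasiline, which can only hold a cis double bond. Epoxides and silyl ethers are inert to the ruthenium carbene.

Step 4
Reactants: 5 (6S)-2,2,6-trimethyl-6-{2-[(2R,3R)-3-{2-[(2R)-3,3-dimethyloxiran-2-yl]ethyl}-3-methyloxiran-2-yl]ethyl}-3,6-dihydro-2H-1,2-oxasiline
Product: 7 (3R,5aR,6R,7S,9aR)-6-ethenyl-2,2,5a,7-tetramethyldecahydro-1-benzoxepine-3,7-diol, via fluorosilyl ether 6 (not isolated)
Conditions: BF3·OEt2 (1.1 equiv), 2,6-di-tert-butyl-4-methylpyridine (0.5 equiv), CH2Cl2 (0.005 M), −78 °C; aq NaHCO3; then K2CO3, MeOH/H2O, rt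
Reagents that add atoms: none
Why: Proposed new method: BF3 activates the terminal 22,23-epoxide, the oxygen of the 18,19-epoxide attacks tertiary C23 from the rear (C22 is untouched and becomes the carbinol carbon), and the bicyclic epoxonium ion is opened at tertiary C19 by C14, the γ-carbon of the allylsilane, with loss of silicon to fluoride so that C13=C12 remains as a vinyl group (SE2'). The closest known reaction type is the Lewis acid tandem oxa-/carbacyclization of 1,5-diepoxides terminated by alkenes, enol silanes or open-chain allyl- and propargylsilanes; what has not been shown is a ring-bound allylsiloxane as terminator. Ring D closes by endo attack of oxygen on the more substituted epoxide carbon and becomes the seven-membered ether when the C19–O bond breaks; ring C closes as a cyclohexane by endo opening of the epoxonium ion at C19, with the attacking double bond outside the new ring. C19 is set by inversion and so follows from the (18R,19R)-epoxide. C14 is set by the tether: the oxasiline can only be cis-fused to the forming ring, which puts C13 and the C15 oxygen on the same face. With the (15S) centre the chair demanded by anti opening has the C15 methyl group equatorial and the C15 oxygen axial (matched case), and the oxasiline is puckered with silicon on the face of C13=C14 remote from C19, so the C12–Si bond turns into alignment with the π system as C14 pyramidalises. The step needs carbon rather than oxygen attack at C19 and cyclization rather than ionisation of the tertiary allylic C15–O bond: oxygen attack would need a chair with the C15 methyl syn-diaxial to the C19 methyl, and the ring holds the C15–O bond near the nodal plane of the alkene, which together with −78 °C and the hindered pyridine base should hold back ionisation and protodesilylation. Basic methanolysis on work-up cleaves the Si–O bond of 6 and gives 7.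

Step 5
Reactants: 7 (3R,5aR,6R,7S,9aR)-6-ethenyl-2,2,5a,7-tetramethyldecahydro-1-benzoxepine-3,7-diol
Product: 8 (3R,5aR,6R,7S,9aR)-6-ethenyl-2,2,5a,7-tetramethyldecahydro-1-benzoxepine-3,7-diyl diacetate
Conditions: Ac2O (6 equiv), Et3N, DMAP (1 equiv), CH2Cl2, rt → 40 °C
Reagents that add atoms: acetic anhydride, CC(=O)OC(C)=O
Why: DMAP-catalysed acylation; the secondary C22 hydroxyl reacts fast, and the axial tertiary C15 hydroxyl needs the stoichiometric acylpyridinium, excess anhydride and warming. Nothing in 7 is base-sensitive and no stereocentre is affected.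

Step 6
Reactants: 9 4-bromobut-1-yne
Product: 11 (5-bromopent-2-yn-1-yl)trimethylsilane, via lithium acetylide 10 (not isolated)
Conditions: n-BuLi, THF, −78 °C; then Me3SiCH2OTf, −78 → 0 °C
Reagents that add atoms: (trimethylsilyl)methyl trifluoromethanesulfonate, C[Si](C)(C)COS(=O)(=O)C(F)(F)F
Why: Deprotonation of the terminal alkyne at −78 °C is much faster than attack on the primary bromide. The acetylide is then alkylated by the very reactive silylmethyl triflate (SN2) to give the propargylsilane.

Step 7
Reactants: 11 (5-bromopent-2-yn-1-yl)trimethylsilane; 12 geranyl chloride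
Product: 14 trimethyl[(7E)-8,12-dimethyltrideca-7,11-dien-2-yn-1-yl]silane, via Grignard reagent 13 (not isolated)
Conditions: Mg, THF, rt; then 12, Li2CuCl4 (3 mol %), THF, −20 → 0 °C
Reagents that add atoms: none
Why: Copper-catalysed coupling of a primary Grignard reagent with an allylic chloride. Attack at the primary carbon is preferred because the other terminus would become quaternary, and the E alkene is retained; the propargylsilane is a spectator.

Step 8
Reactants: 14 trimethyl[(7E)-8,12-dimethyltrideca-7,11-dien-2-yn-1-yl]silane
Product: 15 trimethyl(6-{(2R,3R)-3-[2-((2R)-3,3-dimethyloxiran-2-yl)ethyl]-3-methyloxiran-2-yl}hex-2-yn-1-yl)silane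
Conditions: D-fructose-derived Shi ketone (0.6 equiv), Oxone (2KHSO5·KHSO4·K2SO4), K2CO3, Bu4NHSO4, Na2B4O7/Na2EDTA buffer, MeCN/CH2(OMe)2/H2O, 0 °C
Reagents that add atoms: potassium peroxymonosulfate, [K+].[O-]S(=O)(=O)OO
Why: Shi epoxidation with the same ketone sets C3 (R) and C6/C7 (R,R) in the same sense as in step 1. The alkyne and the propargylic C–Si bond are not attacked by the dioxirane in the buffered medium.

Step 9
Reactants: 15 trimethyl(6-{(2R,3R)-3-[2-((2R)-3,3-dimethyloxiran-2-yl)ethyl]-3-methyloxiran-2-yl}hex-2-yn-1-yl)silane
Product: 16 (3R,5aR,9aR)-6-ethenylidene-2,2,5a-trimethyldecahydro-1-benzoxepin-3-ol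
Conditions: BF3·OEt2 (1.1 equiv), 2,6-di-tert-butyl-4-methylpyridine (0.5 equiv), CH2Cl2 (0.005 M), −78 °C; aq NaHCO3
Reagents that add atoms: none
Why: Lewis acid tandem oxa-/carbacyclization of a 1,5-diepoxide with a propargylsilane terminator: the 6,7-epoxide oxygen attacks C2 of the activated terminal epoxide, and C11 opens the epoxonium ion at C6 anti through a chair, with loss of silicon to give the exocyclic allene. C6 is set by inversion and the ring fusion is trans.

Step 10
Reactants: 16 (3R,5aR,9aR)-6-ethenylidene-2,2,5a-trimethyldecahydro-1-benzoxepin-3-ol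
Product: 17 tert-butyl{[(3R,5aR,9aR)-6-ethenylidene-2,2,5a-trimethyldecahydro-1-benzoxepin-3-yl]oxy}dimethylsilane
Conditions: t-BuMe2SiOTf, 2,6-lutidine, CH2Cl2, −78 → 0 °C
Reagents that add atoms: tert-butyldimethylsilyl trifluoromethanesulfonate, CC(C)(C)[Si](C)(C)OS(=O)(=O)C(F)(F)F
Why: Silylation of a hindered secondary alcohol next to a quaternary carbon needs the silyl triflate with a hindered base. The allene is not nucleophilic enough to interfere, and protecting before ozonolysis avoids enol silane formation.

Step 11
Reactants: 17 tert-butyl{[(3R,5aR,9aR)-6-ethenylidene-2,2,5a-trimethyldecahydro-1-benzoxepin-3-yl]oxy}dimethylsilane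
Product: 18 (3R,5aS,9aR)-3-[(tert-butyldimethylsilyl)oxy]-2,2,5a-trimethyloctahydro-1-benzoxepin-6(2H)-one
Conditions: O3, CH2Cl2, −78 °C; then Me2S, −78 °C → rt
Reagents that add atoms: ozone, [O-][O+]=O
Why: Ozonolysis of the allene cleaves the exocyclic C=C at the ring carbon. An alcohol-free solvent lets any ketene-type fragment be oxidised further instead of being trapped; ethers and the silyl ether are inert.

Step 12
Reactants: 18 (3R,5aS,9aR)-3-[(tert-butyldimethylsilyl)oxy]-2,2,5a-trimethyloctahydro-1-benzoxepin-6(2H)-one
Product: 20 (3R,5aS,9aR)-3-[(tert-butyldimethylsilyl)oxy]-2,2,5a-trimethyl-2,3,4,5,5a,8,9,9a-octahydro-1-benzoxepin-6-yl trifluoromethanesulfonate, via potassium enolate 19 (not isolated)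
Conditions: KN(SiMe3)2, THF, −78 °C; then PhNTf2, −78 → 0 °C
Reagents that add atoms: N-phenylbis(trifluoromethanesulfonimide), O=S(=O)(N(c1ccccc1)S(=O)(=O)C(F)(F)F)C(F)(F)F
Why: Only C10 carries α-hydrogens (C6 is quaternary), so enolate regiochemistry is unambiguous. O-sulfonylation with the triflimide gives the C10=C11 enol triflate.

Step 13
Reactants: 8 (3R,5aR,6R,7S,9aR)-6-ethenyl-2,2,5a,7-tetramethyldecahydro-1-benzoxepine-3,7-diyl diacetate; 20 (3R,5aS,9aR)-3-[(tert-butyldimethylsilyl)oxy]-2,2,5a-trimethyl-2,3,4,5,5a,8,9,9a-octahydro-1-benzoxepin-6-yl trifluoromethanesulfonate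
Product: 22 C10=C11 alkene with C3 silyl ether and C15/C22 diacetate (3R,6R,7R,14R,15S,18R,19R,22R), via B-alkyl-9-BBN 21 (not isolated)
Conditions: 9-BBN-H (dimer), THF, 0 °C → rt; then 20, Pd(dppf)Cl2 (10 mol %), AsPh3, Cs2CO3, DMF/THF/H2O, rt → 45 °C
Reagents that add atoms: none
Why: Anti-Markovnikov hydroboration of the vinyl group by 9-BBN (acetates inert), then B-alkyl Suzuki–Miyaura coupling with the enol triflate forms C11–C12 with retention of the alkene position. The dppf/AsPh3 system is chosen for an alkenyl triflate next to a quaternary carbon, and carbonate at moderate temperature spares the acetates.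

Step 14
Reactants: 22 C10=C11 alkene with C3 silyl ether and C15/C22 diacetate (3R,6R,7R,14R,15S,18R,19R,22R)
Product: 24 C10 alcohol with C3 silyl ether and C15/C22 diacetate (3R,6R,7R,10R,11R,14R,15S,18R,19R,22R), via alkylborane 23 (not isolated)
Conditions: BH3·SMe2, THF, 0 °C → rt; then NaBO3·4H2O, THF/H2O, rt
Reagents that add atoms: sodium perborate, [Na+].[Na+].O[B-]1(O)OO[B-](O)(O)OO1
Why: Hydroboration–oxidation; boron goes to the less substituted C10 and the syn addition takes place on the face opposite the axial C6 methyl group, so H on C11 is cis to H on C7 and C12 becomes equatorial and cis to the C6 methyl as in the target. Perborate oxidises the C–B bond with retention without hydrolysing the acetates.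

Step 15
Reactants: 24 C10 alcohol with C3 silyl ether and C15/C22 diacetate (3R,6R,7R,10R,11R,14R,15S,18R,19R,22R)
Product: 25 C10 ketone with C3 silyl ether and C15/C22 diacetate (3R,6R,7R,11R,14R,15S,18R,19R,22R)
Conditions: Dess–Martin periodinane, NaHCO3, CH2Cl2, rt
Reagents that add atoms: none
Why: Dess–Martin oxidation of the only free hydroxyl under buffered conditions. C11 already has the thermodynamically preferred equatorial substituent, so enolisation cannot scramble it.

Step 16
Reactants: 25 C10 ketone with C3 silyl ether and C15/C22 diacetate (3R,6R,7R,11R,14R,15S,18R,19R,22R)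
Product: 26 C10 methylene compound with C3 silyl ether and C15/C22 diacetate (3R,6R,7R,11S,14R,15S,18R,19R,22R)
Conditions: Zn, CH2Br2, TiCl4, THF/CH2Cl2, 0 °C → rt
Reagents that add atoms: dibromomethane, BrCBr
Why: Takai–Lombardo methylenation; the titanium–zinc methylene reagent is not basic, so C11 is not epimerised and the acetates are not attacked, and it is suited to hindered enolisable ketones.

Step 17
Reactants: 26 C10 methylene compound with C3 silyl ether and C15/C22 diacetate (3R,6R,7R,11S,14R,15S,18R,19R,22R)
Product: 27 CNP0412606.2 (3R,6R,7R,11S,14R,15S,18R,19R,22R)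
Conditions: HF·pyridine, pyridine, THF, 0 °C → rt
Reagents that add atoms: none
Why: Fluoride cleavage of the silyl ether in a buffered medium; both acetates and the exocyclic alkene are stable, and C3–OH is too remote from either ester for acyl migration.

Compound list

1 | (3S,6E)-nerolidol | C=C[C@@](C)(O)CC/C=C(C)/CCC=C(C)C | starting material
2 | (3S,6R,7R,10R)-6,7:10,11-diepoxy-3,7,11-trimethyldodec-1-en-3-ol | C=C[C@@](C)(O)CC[C@H]1O[C@]1(C)CC[C@H]1OC1(C)C | intermediate
3 | allylchlorodimethylsilane | C=CC[Si](C)(C)Cl | starting material
4 | allyl{[(3S,6R,7R,10R)-6,7:10,11-diepoxy-3,7,11-trimethyldodec-1-en-3-yl]oxy}dimethylsilane | C=C[C@@](C)(O[Si](C)(C)CC=C)CC[C@H]1O[C@]1(C)CC[C@H]1OC1(C)C | intermediate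
5 | (6S)-2,2,6-trimethyl-6-{2-[(2R,3R)-3-{2-[(2R)-3,3-dimethyloxiran-2-yl]ethyl}-3-methyloxiran-2-yl]ethyl}-3,6-dihydro-2H-1,2-oxasiline (key-step precursor) | C[Si]1(C)C/C=C\[C@@](C)(O1)CC[C@H]2O[C@]2(C)CC[C@H]2OC2(C)C | intermediate
6 | (3R,5aR,6R,7S,9aR)-6-ethenyl-7-[(fluorodimethylsilyl)oxy]-2,2,5a,7-tetramethyldecahydro-1-benzoxepin-3-ol | C=C[C@@H]1[C@@]2(C)CC[C@@H](O)C(C)(C)O[C@@H]2CC[C@]1(C)O[Si](C)(C)F | intermediate
7 | (3R,5aR,6R,7S,9aR)-6-ethenyl-2,2,5a,7-tetramethyldecahydro-1-benzoxepine-3,7-diol (key-step product) | C=C[C@@H]1[C@@]2(C)CC[C@@H](O)C(C)(C)O[C@@H]2CC[C@]1(C)O | intermediate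
8 | (3R,5aR,6R,7S,9aR)-6-ethenyl-2,2,5a,7-tetramethyldecahydro-1-benzoxepine-3,7-diyl diacetate | C=C[C@@H]1[C@@]2(C)CC[C@@H](OC(C)=O)C(C)(C)O[C@@H]2CC[C@]1(C)OC(C)=O | intermediate
9 | 4-bromobut-1-yne | C#CCCBr | starting material
10 | (4-bromobut-1-yn-1-yl)lithium | [Li]C#CCCBr | intermediate
11 | (5-bromopent-2-yn-1-yl)trimethylsilane | C[Si](C)(C)CC#CCCBr | intermediate
12 | geranyl chloride, (2E)-1-chloro-3,7-dimethylocta-2,6-diene | ClC/C=C(\C)CCC=C(C)C | starting material
13 | [5-(trimethylsilyl)pent-3-yn-1-yl]magnesium bromide | C[Si](C)(C)CC#CCC[Mg]Br | intermediate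
14 | trimethyl[(7E)-8,12-dimethyltrideca-7,11-dien-2-yn-1-yl]silane | C[Si](C)(C)CC#CCCC/C=C(\C)CCC=C(C)C | intermediate
15 | trimethyl(6-{(2R,3R)-3-[2-((2R)-3,3-dimethyloxiran-2-yl)ethyl]-3-methyloxiran-2-yl}hex-2-yn-1-yl)silane | C[Si](C)(C)CC#CCCC[C@H]1O[C@]1(C)CC[C@H]1OC1(C)C | intermediate
16 | (3R,5aR,9aR)-6-ethenylidene-2,2,5a-trimethyldecahydro-1-benzoxepin-3-ol | C=C=C1CCC[C@H]2OC(C)(C)[C@H](O)CC[C@]12C | intermediate
17 | tert-butyl{[(3R,5aR,9aR)-6-ethenylidene-2,2,5a-trimethyldecahydro-1-benzoxepin-3-yl]oxy}dimethylsilane | C=C=C1CCC[C@H]2OC(C)(C)[C@H](O[Si](C)(C)C(C)(C)C)CC[C@]12C | intermediate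
18 | (3R,5aS,9aR)-3-[(tert-butyldimethylsilyl)oxy]-2,2,5a-trimethyloctahydro-1-benzoxepin-6(2H)-one | O=C1CCC[C@H]2OC(C)(C)[C@H](O[Si](C)(C)C(C)(C)C)CC[C@]12C | intermediate
19 | potassium enolate of 18 | [K+].[O-]C1=CCC[C@H]2OC(C)(C)[C@H](O[Si](C)(C)C(C)(C)C)CC[C@]12C | intermediate
20 | (3R,5aS,9aR)-3-[(tert-butyldimethylsilyl)oxy]-2,2,5a-trimethyl-2,3,4,5,5a,8,9,9a-octahydro-1-benzoxepin-6-yl trifluoromethanesulfonate | FC(F)(F)S(=O)(=O)OC1=CCC[C@H]2OC(C)(C)[C@H](O[Si](C)(C)C(C)(C)C)CC[C@]12C | intermediate
21 | 9-{2-[(3R,5aR,6R,7S,9aR)-3,7-diacetoxy-2,2,5a,7-tetramethyldecahydro-1-benzoxepin-6-yl]ethyl}-9-borabicyclo[3.3.1]nonane | C1CCC2CCCC1B2CC[C@@H]1[C@@]2(C)CC[C@@H](OC(C)=O)C(C)(C)O[C@@H]2CC[C@]1(C)OC(C)=O | intermediate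
22 | coupled C10=C11 alkene, C3 tert-butyldimethylsilyl ether, C15/C22 diacetate (3R,6R,7R,14R,15S,18R,19R,22R) | C1(=CCC[C@H]2OC(C)(C)[C@H](O[Si](C)(C)C(C)(C)C)CC[C@]12C)CC[C@@H]1[C@@]2(C)CC[C@@H](OC(C)=O)C(C)(C)O[C@@H]2CC[C@]1(C)OC(C)=O | intermediate
23 | C10 borane (BH2 on C10, H on C11, both cis to H on C7) | B[C@@H]1CC[C@H]2OC(C)(C)[C@H](O[Si](C)(C)C(C)(C)C)CC[C@]2(C)[C@H]1CC[C@@H]1[C@@]2(C)CC[C@@H](OC(C)=O)C(C)(C)O[C@@H]2CC[C@]1(C)OC(C)=O | intermediate
24 | C10 alcohol, C3 silyl ether, C15/C22 diacetate (3R,6R,7R,10R,11R,14R,15S,18R,19R,22R) | O[C@@H]1CC[C@H]2OC(C)(C)[C@H](O[Si](C)(C)C(C)(C)C)CC[C@]2(C)[C@H]1CC[C@@H]1[C@@]2(C)CC[C@@H](OC(C)=O)C(C)(C)O[C@@H]2CC[C@]1(C)OC(C)=O | intermediate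
25 | C10 ketone, C3 silyl ether, C15/C22 diacetate (3R,6R,7R,11R,14R,15S,18R,19R,22R) | O=C1CC[C@H]2OC(C)(C)[C@H](O[Si](C)(C)C(C)(C)C)CC[C@]2(C)[C@H]1CC[C@@H]1[C@@]2(C)CC[C@@H](OC(C)=O)C(C)(C)O[C@@H]2CC[C@]1(C)OC(C)=O | intermediate
26 | C10 methylene compound, C3 silyl ether, C15/C22 diacetate (3R,6R,7R,11S,14R,15S,18R,19R,22R) | C=C1CC[C@H]2OC(C)(C)[C@H](O[Si](C)(C)C(C)(C)C)CC[C@]2(C)[C@H]1CC[C@@H]1[C@@]2(C)CC[C@@H](OC(C)=O)C(C)(C)O[C@@H]2CC[C@]1(C)OC(C)=O | intermediate
27 | CNP0412606.2 (3R,6R,7R,11S,14R,15S,18R,19R,22R) | C=C1CC[C@H]2OC(C)(C)[C@H](O)CC[C@]2(C)[C@H]1CC[C@@H]1[C@@]2(C)CC[C@@H](OC(C)=O)C(C)(C)O[C@@H]2CC[C@]1(C)OC(C)=O | target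

Total step count: 17. Longest linear sequence: 12 steps (steps 6–17, from 9); the ring C/D branch is 5 steps (1–5) and joins at step 13.

Steps least certain to work

Step 4 (key step, new terminator). The most likely failure is attack of the siloxane oxygen, not C14, on the epoxonium ion, or ionisation of the tertiary allylic C15–O bond with loss of silicon to a diene. The cause is that the ring-bound C–Si bond is only partly aligned with the π system, so the terminator is a weaker nucleophile than an open-chain allylsilane. The fallback uses known chemistry, sets out from 2 and returns at 7. The tertiary alcohol of 2 is protected (Et3SiCl, imidazole, DMAP, DMF) as the triethylsilyl ether F1. Its vinyl group is joined to allyltrimethylsilane by cross-metathesis (second-generation Hoveyda–Grubbs catalyst RuCl2(=CH-C6H4-2-OiPr)(H2IMes), CH2Cl2, 40 °C) to give the open-chain (E)-allylsilane F2. The established BF3·OEt2 cascade with an allylsilane terminator should then give the bicyclic silyl ether F3, and Bu4NF gives 7. The price is one more step and the loss of tether control at C14: a chair with the alkene equatorial is expected, but epimers may have to be separated.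

Step 9. The likely failure is a non-concerted course: rearrangement of an activated epoxide to a carbonyl compound, or capture of the epoxonium ion by fluoride, because the linear propargylsilane must bend to reach C6 and is a modest nucleophile. The fallback sets out from 12 and returns at 18. Coupling of 12 with but-3-enylmagnesium bromide (Li2CuCl4) gives (6E)-7,11-dimethyldodeca-1,6,10-triene F4, and Shi epoxidation as in step 8 gives the diepoxide F5. Cross-metathesis with allyltrimethylsilane (second-generation Grubbs catalyst) gives the open-chain allylsilane F6, whose BF3·OEt2 cascade should give the C11-vinyl bicyclic alcohol F7 (C11 configuration of no consequence). Silylation as in step 10 gives the silyl ether F8, isomerisation with RuHCl(CO)(PPh3)3 (toluene, 80 °C) gives the ethylidene compound F9, and ozonolysis gives 18.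

Step 13. The likely failure is slow oxidative addition and transmetalation at the alkenyl triflate next to the quaternary C6, so that protodeboronation or β-hydride elimination takes over, together with partial hydrolysis of the C22 acetate in the basic aqueous medium. The fallback sets out from 8 and returns at 22, replacing the boron-based coupling by a neutral, anhydrous zinc-based one. Hydroboration–oxidation of 8 (9-BBN-H; NaBO3·4H2O) gives the primary alcohol F10, and I2, PPh3 and imidazole give the iodide F11. Zinc insertion (Zn, LiCl, THF) gives the alkylzinc iodide F12, which is coupled with 20 in a Negishi reaction (Pd(OAc)2, SPhos, THF, rt).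

Step 14. The likely failure is sluggish addition of borane to the hindered trisubstituted alkene, which would leave time for reduction of the acetates or incomplete conversion. The fallback sets out from 22 and returns at 25 without a hydroboration. Dihydroxylation (OsO4 cat., N-methylmorpholine N-oxide) from the face opposite the C6 methyl group gives the C10,C11-diol F13. Dess–Martin oxidation of its secondary hydroxyl gives the α-hydroxy ketone F14, and SmI2 (THF/MeOH, −78 °C) removes the tertiary α-hydroxyl. Protonation of the samarium enolate, with DBU equilibration if needed, places C12 equatorial and gives 25.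

Step 16. The likely failure is enolisation in place of addition at the hindered C10 carbonyl, or slow attack on the C22 acetate if the reaction is forced. The fallback sets out from 25 and returns at 27 by a two-stage Peterson olefination. Me3SiCH2Li with CeCl3 (THF, −78 °C), a reagent that adds to ketones in preference to esters, gives the β-hydroxysilane F15. HF·pyridine then effects both the elimination to the exocyclic alkene and the cleavage of the C3 silyl ether.

Further compounds

F1 | step 4 | triethylsilyl ether of 2 | C=C[C@@](C)(O[Si](CC)(CC)CC)CC[C@H]1O[C@]1(C)CC[C@H]1OC1(C)C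
F2 | step 4 | open-chain (E)-allylsilane, C15 triethylsilyl ether | C[Si](C)(C)C/C=C/[C@@](C)(O[Si](CC)(CC)CC)CC[C@H]1O[C@]1(C)CC[C@H]1OC1(C)C
F3 | step 4 | 7-O-triethylsilyl ether of 7 | C=C[C@@H]1[C@@]2(C)CC[C@@H](O)C(C)(C)O[C@@H]2CC[C@]1(C)O[Si](CC)(CC)CC
F4 | step 9 | (6E)-7,11-dimethyldodeca-1,6,10-triene | C=CCCC/C=C(\C)CCC=C(C)C
F5 | step 9 | (6R,7R,10R)-6,7:10,11-diepoxy-7,11-dimethyldodec-1-ene | C=CCCC[C@H]1O[C@]1(C)CC[C@H]1OC1(C)C
F6 | step 9 | open-chain (E)-allylsilane diepoxide | C[Si](C)(C)C/C=C/CCC[C@H]1O[C@]1(C)CC[C@H]1OC1(C)C
F7 | step 9 | (3R,5aR,9aR)-6-ethenyl-2,2,5a-trimethyldecahydro-1-benzoxepin-3-ol (vinyl equatorial drawn) | C=C[C@H]1CCC[C@H]2OC(C)(C)[C@H](O)CC[C@]12C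
F8 | step 9 | tert-butyldimethylsilyl ether of F7 | C=C[C@H]1CCC[C@H]2OC(C)(C)[C@H](O[Si](C)(C)C(C)(C)C)CC[C@]12C
F9 | step 9 | 6-ethylidene isomer of F8 | CC=C1CCC[C@H]2OC(C)(C)[C@H](O[Si](C)(C)C(C)(C)C)CC[C@]12C
F10 | step 13 | C12 primary alcohol from 8 | OCC[C@@H]1[C@@]2(C)CC[C@@H](OC(C)=O)C(C)(C)O[C@@H]2CC[C@]1(C)OC(C)=O
F11 | step 13 | C12 iodide | ICC[C@@H]1[C@@]2(C)CC[C@@H](OC(C)=O)C(C)(C)O[C@@H]2CC[C@]1(C)OC(C)=O
F12 | step 13 | C12 alkylzinc iodide | I[Zn]CC[C@@H]1[C@@]2(C)CC[C@@H](OC(C)=O)C(C)(C)O[C@@H]2CC[C@]1(C)OC(C)=O
F13 | step 14 | C10,C11-diol from 22 | O[C@@H]1CC[C@H]2OC(C)(C)[C@H](O[Si](C)(C)C(C)(C)C)CC[C@]2(C)[C@@]1(O)CC[C@@H]1[C@@]2(C)CC[C@@H](OC(C)=O)C(C)(C)O[C@@H]2CC[C@]1(C)OC(C)=O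
F14 | step 14 | C11-hydroxy C10 ketone | O=C1CC[C@H]2OC(C)(C)[C@H](O[Si](C)(C)C(C)(C)C)CC[C@]2(C)[C@@]1(O)CC[C@@H]1[C@@]2(C)CC[C@@H](OC(C)=O)C(C)(C)O[C@@H]2CC[C@]1(C)OC(C)=O
F15 | step 16 | C10 β-hydroxysilane from 25 | C[Si](C)(C)CC1(O)CC[C@H]2OC(C)(C)[C@H](O[Si](C)(C)C(C)(C)C)CC[C@]2(C)[C@H]1CC[C@@H]1[C@@]2(C)CC[C@@H](OC(C)=O)C(C)(C)O[C@@H]2CC[C@]1(C)OC(C)=O
A1 | alternative 1 | bibenzyl bis(2-methoxybenzamide) of (S)-2-(methoxymethyl)pyrrolidine | COC[C@@H]1CCCN1C(=O)c1c(OC)cccc1CCc1cccc(OC)c1C(=O)N1CCC[C@H]1COC
A2 | alternative 1 | bis(1-methyl-2-methoxycyclohexa-2,5-diene-1-carboxamide) | COC[C@@H]1CCCN1C(=O)[C@@]2(C)C(OC)=CCC=C2CCC2=CCC=C(OC)[C@]2(C)C(=O)N1CCC[C@H]1COC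
A3 | alternative 2 | diepoxy 2-(trimethylsilylmethyl)alkene with C12 silyl ether | C[Si](C)(C)C/C(=C\CO[Si](c1ccccc1)(c1ccccc1)C(C)(C)C)CC[C@H]1O[C@]1(C)CC[C@H]1OC1(C)C
A4 | alternative 2 | ring A/B bicycle with C10 methylene and C12 silyl ether | C=C1CC[C@H]2OC(C)(C)[C@H](O)CC[C@]2(C)[C@H]1CO[Si](c1ccccc1)(c1ccccc1)C(C)(C)C
A5 | alternative 3 | ring D keto aldehyde | O=CC[C@@]1(C)CC[C@@H](OC(C)=O)C(C)(C)O[C@@H]1CCC(C)=O
A6 | alternative 3 | ring C/D β-hydroxy aldehyde | O=C[C@@H]1[C@@]2(C)CC[C@@H](OC(C)=O)C(C)(C)O[C@@H]2CC[C@]1(C)O
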